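A direct plan would keep ring A of olivetol, add its third oxygen by formylation and Dakin oxidation, turn that oxygen into a terminal ethynyl ether beside a free phenol, compound A1, and esterify the phenol with a ketal-bearing ynoic acid to the tethered diyne A2. Ring B and a seven-membered lactone would then be closed together by a [Rh(cod)2]BF4/BINAP-catalysed [2+2+2] cycloaddition of A2 with methoxyethyne A3 to the depsidone A4, and A4 would be debenzylated, deketalised and opened with hydroxide. Its weakest points would be:
(a) the cycloaddition, which would have to close an ether–ester tether of seven atoms never used in this reaction, with the orientation of A3 and the self-coupling of A2 left to chance, on the most advanced material;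
(b) the generation of the ethynyl ether A1 with excess n-BuLi next to a free phenol and its passage through an esterification, since such ynol ethers hydrate, polymerise and add phenols readily;
(c) the run of seven steps on ring A that would add no more than one oxygen and two carbons.

**Plan of the new route**

Ring B is numbered C1 (carboxyl), C2 (ether oxygen), C4 (methoxy), C6 (pentanoyl); ring A is numbered C1' (ether oxygen), C2' and C4' (hydroxyls), C6' (pentyl). The retrosynthesis cuts two bonds at neighbouring atoms of ring B in one operation, O–C2 and C1–CO2H, and so leaves a ring A phenol, an aryne and carbon dioxide. The feature that allows this: the ether oxygen, the carboxyl and the pentanoyl group stand on the three neighbouring atoms C2, C1 and C6, so C1 and C2 can be the two ends of an aryne triple bond, and the masked pentanoyl group at C6 beside that bond decides which end takes the oxygen. Both benzene rings are bought (olivetol, 4-methoxyphenol) and no ring is closed at any stage, so there is no cycloaddition of tethered alkynes, no ethynyl ether and no lactone to open. Ring A is ready in three steps and one acid treatment removes all protecting groups.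

Key step: step 8

Remark: the target is taken as the open keto acid of the given structure; 2-acylbenzoic acids can equilibrate with their cyclic hydroxylactone form, which does not change the route.

**Route**

Step 1
Reactants: 1 olivetol (5-pentylbenzene-1,3-diol)
Product: 2 1,3-bis(methoxymethoxy)-5-pentylbenzene
Conditions: MOMCl (2.5 equiv), i-Pr2NEt (3 equiv), CH2Cl2, 0 °C → rt
Reagents that add atoms: chloromethyl methyl ether, COCCl
Why: Williamson-type O-alkylation with an α-chloro ether caps both phenols of the symmetrical resorcinol as methoxymethyl acetals, which cannot migrate between neighbouring oxygens later and fall together with the ketal in the last step.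

Step 2
Reactants: 2 1,3-bis(methoxymethoxy)-5-pentylbenzene
Product: 3 2-bromo-1,5-bis(methoxymethoxy)-3-pentylbenzene
Conditions: NBS (1.0 equiv), MeCN, −20 → 0 °C, dark
Reagents that add atoms: N-bromosuccinimide, O=C1CCC(=O)N1Br
Why: Electrophilic aromatic bromination should take the position para to one acetal oxygen and ortho to the other (beside the pentyl chain), as is usual for 5-alkylresorcinol diethers, because the position between the two oxygens is the more crowded, and one equivalent of NBS at low temperature limits twofold bromination.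

Step 3
Reactants: 3 2-bromo-1,5-bis(methoxymethoxy)-3-pentylbenzene
Product: 6 2,4-bis(methoxymethoxy)-6-pentylphenol, via aryllithium 4 (not isolated), via dimethyl arylboronate 5 (not isolated)
Conditions: n-BuLi (1.1 equiv), THF, −78 °C; B(OMe)3 (1.5 equiv), −78 °C → rt; then 30% H2O2, aq. NaOH, 0 °C → rt
Reagents that add atoms: hydrogen peroxide, OO
Why: Bromine–lithium exchange, borylation and boronate oxidation (1,2-shift of the aryl group from boron to oxygen) put the hydroxyl exactly at the brominated carbon, whereas direct lithiation would go between the two acetal oxygens, and this oxygen becomes the ether oxygen of the target.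

Step 4
Reactants: 7 4-methoxyphenol; 8 pentanoic acid
Product: 10 1-(2-hydroxy-5-methoxyphenyl)pentan-1-one, via 4-methoxyphenyl pentanoate 9 (not isolated)
Conditions: 8 (1.2 equiv), neat BF3·OEt2, 100 °C; then aq. NaOAc
Reagents that add atoms: none
Why: O-Acylation followed by Fries rearrangement under BF3 can only place the acyl group ortho to the hydroxyl, because the para position of 7 is blocked by the methoxy group.

Step 5
Reactants: 10 1-(2-hydroxy-5-methoxyphenyl)pentan-1-one
Product: 11 1-(3-bromo-2-hydroxy-5-methoxyphenyl)pentan-1-one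
Conditions: NBS (1.05 equiv), i-Pr2NH (10 mol%), CH2Cl2, 0 °C
Reagents that add atoms: N-bromosuccinimide, O=C1CCC(=O)N1Br
Why: Amine-catalysed ortho-bromination of a phenol with NBS should go to the free position next to the hydroxyl, the only one that the hydroxyl activates and the acyl group does not deactivate (as in the bromination of 5-methoxysalicylaldehyde), while the neutral conditions leave the α-methylene of the ketone alone.

Step 6
Reactants: 11 1-(3-bromo-2-hydroxy-5-methoxyphenyl)pentan-1-one
Product: 13 [2-bromo-6-(2-butyl-1,3-dioxolan-2-yl)-4-methoxyphenoxy]trimethylsilane, via silyl ether 12 (not isolated)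
Conditions: (Me3Si)2NH (1.0 equiv), THF, 65 °C, volatiles removed; 1,2-bis(trimethylsilyloxy)ethane (1.5 equiv), Me3SiOTf (5 mol%), CH2Cl2, −20 → 0 °C; pyridine quench, pentane, filtration through basic Al2O3, volatiles and excess reagent removed at 0.1 mbar; stored under Ar
Reagents that add atoms: hexamethyldisilazane, C[Si](C)(C)N[Si](C)(C)C; 1,2-bis(trimethylsilyloxy)ethane, C[Si](C)(C)OCCO[Si](C)(C)C
Why: Noyori ketalisation of the O-silylated ketone, in which silylation first removes the hydrogen bond that makes ortho-hydroxyaryl ketones slow to ketalise, the bis-silyl glycol and catalytic Me3SiOTf then form the dioxolane at low temperature driven by hexamethyldisiloxane, and the non-aqueous work-up keeps the aryl silyl ether, flanked on both sides, that the next step needs.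

Step 7
Reactants: 13 [2-bromo-6-(2-butyl-1,3-dioxolan-2-yl)-4-methoxyphenoxy]trimethylsilane
Product: 16 2-(2-butyl-1,3-dioxolan-2-yl)-4-methoxy-6-(trimethylsilyl)phenyl trifluoromethanesulfonate, via aryllithium 14 (not isolated), via lithium phenolate 15 (not isolated)
Conditions: n-BuLi (1.1 equiv), THF, −100 → −78 °C; Tf2O (1.2 equiv), −100 → −78 °C; then cold aq. NaHCO3
Reagents that add atoms: trifluoromethanesulfonic anhydride, O=S(=O)(OS(=O)(=O)C(F)(F)F)C(F)(F)F
Why: 2-Silylaryl triflate synthesis by retro-Brook rearrangement, in which bromine–lithium exchange on the aryl silyl ether is followed by 1,3-migration of silicon from oxygen to carbon and the lithium phenolate so formed is triflated in the same flask, the dioxolane being inert to n-BuLi at this temperature.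

Step 8
Reactants: 6 2,4-bis(methoxymethoxy)-6-pentylphenol; 16 2-(2-butyl-1,3-dioxolan-2-yl)-4-methoxy-6-(trimethylsilyl)phenyl trifluoromethanesulfonate
Product: 20 2-[2,4-bis(methoxymethoxy)-6-pentylphenoxy]-6-(2-butyl-1,3-dioxolan-2-yl)-4-methoxybenzoic acid, via potassium phenolate 17 (not isolated), via aryne 18 (not isolated), via arylpotassium 19 (not isolated)
Conditions: 6, KH (1.05 equiv), THF, 0 °C; KF (3 equiv), 18-crown-6 (3 equiv), CO2 (1 atm); 16 (1.3 equiv) in THF added over 4 h, 0 °C → rt; then cold 10% aq. KHSO4 to pH 4; crude acid used directly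
Reagents that add atoms: carbon dioxide, O=C=O
Why: Proposed new method: fluoride takes the silyl group of 16 and loss of triflate gives aryne 18, whose triple bond lies between C1 and C2 of ring B; the potassium phenolate 17 adds through oxygen to C2 and the aryl carbanion 19 left at C1 is caught by carbon dioxide, so that the diaryl ether bond O–C2 and the bond C1–CO2H form in one operation. The closest known reaction types are the O-arylation of phenols by arynes from 2-silylaryl triflates and the three-component coupling of arynes with secondary amines or halide ions and carbon dioxide to 2-substituted benzoic acids; a phenolate has not been shown as the nucleophile of such a carboxylative coupling. No ring is closed and no stereocentre is formed. The step needs oxygen at C2 and carbon at C1: the quaternary dioxolane carbon at C6, beside the triple bond, shields C1 against the phenolate, which is itself flanked by two ortho substituents, and as a carbon that bears two oxygens it stabilises by induction the negative charge that builds up at C1, as sigma-withdrawing groups do in other 3-substituted arynes, so attack at the far carbon C2 should outweigh the weak opposite bias of the methoxy group at C4. It also needs carbon dioxide to win against protonation of 19: the phenol is deprotonated beforehand with KH so that no O–H or N–H acid remains, THF replaces acetonitrile, the dioxolane oxygens can hold the potassium ion at C1, and 16 is added slowly so that 18 always meets an excess of 17.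

Step 9
Reactants: 20 2-[2,4-bis(methoxymethoxy)-6-pentylphenoxy]-6-(2-butyl-1,3-dioxolan-2-yl)-4-methoxybenzoic acid
Product: 21 2-(2,4-dihydroxy-6-pentylphenoxy)-4-methoxy-6-pentanoylbenzoic acid
Conditions: 3 M aq. HCl/MeOH/THF (1:3:3), 45 °C; MeOH removed; then 1 M aq. HCl/THF (1:1), rt
Reagents that add atoms: water, O
Why: Acid-catalysed acetal cleavage removes both methoxymethyl ethers and the dioxolane in one operation, methanol carrying the formaldehyde off as dimethoxymethane so that it cannot attack the electron-rich ring A, and the water-rich finish should return any methyl pseudo-ester of the keto acid to the free acid.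

**Compound list**

1 | olivetol (5-pentylbenzene-1,3-diol) | CCCCCc1cc(O)cc(O)c1 | starting material
2 | 1,3-bis(methoxymethoxy)-5-pentylbenzene | CCCCCc1cc(OCOC)cc(OCOC)c1 | intermediate
3 | 2-bromo-1,5-bis(methoxymethoxy)-3-pentylbenzene | CCCCCc1cc(OCOC)cc(OCOC)c1Br | intermediate
4 | [2,4-bis(methoxymethoxy)-6-pentylphenyl]lithium (aryllithium, not isolated) | [Li]c1c(CCCCC)cc(OCOC)cc1OCOC | intermediate
5 | dimethyl [2,4-bis(methoxymethoxy)-6-pentylphenyl]boronate (not isolated) | CCCCCc1cc(OCOC)cc(OCOC)c1B(OC)OC | intermediate
6 | 2,4-bis(methoxymethoxy)-6-pentylphenol | CCCCCc1cc(OCOC)cc(OCOC)c1O | intermediate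
7 | 4-methoxyphenol | COc1ccc(O)cc1 | starting material
8 | pentanoic acid | CCCCC(=O)O | starting material
9 | 4-methoxyphenyl pentanoate (not isolated) | CCCCC(=O)Oc1ccc(OC)cc1 | intermediate
10 | 1-(2-hydroxy-5-methoxyphenyl)pentan-1-one | CCCCC(=O)c1cc(OC)ccc1O | intermediate
11 | 1-(3-bromo-2-hydroxy-5-methoxyphenyl)pentan-1-one | CCCCC(=O)c1cc(OC)cc(Br)c1O | intermediate
12 | 1-[3-bromo-5-methoxy-2-(trimethylsilyloxy)phenyl]pentan-1-one (silyl ether, not isolated) | CCCCC(=O)c1cc(OC)cc(Br)c1O[Si](C)(C)C | intermediate
13 | [2-bromo-6-(2-butyl-1,3-dioxolan-2-yl)-4-methoxyphenoxy]trimethylsilane | CCCCC1(OCCO1)c1cc(OC)cc(Br)c1O[Si](C)(C)C | intermediate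
14 | [3-(2-butyl-1,3-dioxolan-2-yl)-5-methoxy-2-(trimethylsilyloxy)phenyl]lithium (aryllithium, not isolated) | CCCCC1(OCCO1)c1cc(OC)cc([Li])c1O[Si](C)(C)C | intermediate
15 | lithium 2-(2-butyl-1,3-dioxolan-2-yl)-4-methoxy-6-(trimethylsilyl)phenolate (not isolated) | CCCCC1(OCCO1)c1cc(OC)cc([Si](C)(C)C)c1O[Li] | intermediate
16 | 2-(2-butyl-1,3-dioxolan-2-yl)-4-methoxy-6-(trimethylsilyl)phenyl trifluoromethanesulfonate | CCCCC1(OCCO1)c1cc(OC)cc([Si](C)(C)C)c1OS(=O)(=O)C(F)(F)F | intermediate
17 | potassium 2,4-bis(methoxymethoxy)-6-pentylphenolate (not isolated) | CCCCCc1cc(OCOC)cc(OCOC)c1O[K] | intermediate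
18 | 3-(2-butyl-1,3-dioxolan-2-yl)-5-methoxybenzyne (aryne with the triple bond between C1 and C2 of ring B, not isolated) | CCCCC1(OCCO1)C1=CC(OC)=CC#C1 | intermediate
19 | {2-[2,4-bis(methoxymethoxy)-6-pentylphenoxy]-6-(2-butyl-1,3-dioxolan-2-yl)-4-methoxyphenyl}potassium (arylpotassium, not isolated) | [K]c1c(Oc2c(CCCCC)cc(OCOC)cc2OCOC)cc(OC)cc1C1(CCCC)OCCO1 | intermediate
20 | 2-[2,4-bis(methoxymethoxy)-6-pentylphenoxy]-6-(2-butyl-1,3-dioxolan-2-yl)-4-methoxybenzoic acid | CCCCCc1cc(OCOC)cc(OCOC)c1Oc1cc(OC)cc(C2(CCCC)OCCO2)c1C(=O)O | intermediate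
21 | 2-(2,4-dihydroxy-6-pentylphenoxy)-4-methoxy-6-pentanoylbenzoic acid | CCCCCc1cc(O)cc(O)c1Oc1cc(OC)cc(C(=O)CCCC)c1C(=O)O | target

Total step count: 9. Longest linear sequence: 6 steps (steps 4, 5, 6, 7, 8, 9, from 4-methoxyphenol).

**Steps most likely to fail**

Step 8 (proposed new method). The aryl carbanion may be protonated before it meets carbon dioxide, the phenolate may be carboxylated before it meets the aryne and then add through a carboxylate oxygen, or the addition may take the wrong orientation. The fallback uses known reactions and runs from 13 and 6 back to 20. Compound 13 would be desilylated (K2CO3 cat., MeOH, 0 °C) to 2-bromo-6-(2-butyl-1,3-dioxolan-2-yl)-4-methoxyphenol F1 and this phenol would be triflated (Tf2O, pyridine, CH2Cl2, 0 °C) to 2-bromo-6-(2-butyl-1,3-dioxolan-2-yl)-4-methoxyphenyl trifluoromethanesulfonate F2. An Ullmann ether synthesis of the bromide F2 with 6 (CuI, picolinic acid, K3PO4, DMSO, 90 °C), in which copper engages the bromide and not the triflate, would give 2-[2,4-bis(methoxymethoxy)-6-pentylphenoxy]-6-(2-butyl-1,3-dioxolan-2-yl)-4-methoxyphenyl trifluoromethanesulfonate F3. Hydroxycarbonylation of the triflate F3 (Pd(OAc)2, dppf, CO 1 atm, KOAc, DMSO, 80 °C) would give 20. The two bonds at C2 and C1 are then made one after the other, and their positions are fixed by the bromine and the triflate.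

Step 6. Ketalisation of the hindered, electronically deactivated aryl ketone may stay incomplete, or the dioxolane may open again under the silyl triflate before the quench. The fallback runs from 11 to 21 and masks the ketone as an alkene that is cleaved oxidatively late. Wittig methylenation of 11 (Ph3P=CH2, 3 equiv, THF, 0 °C → rt) would give 2-bromo-6-(hex-1-en-2-yl)-4-methoxyphenol F4. Silylation of F4 ((Me3Si)2NH, THF, 65 °C, volatiles removed) would give [2-bromo-6-(hex-1-en-2-yl)-4-methoxyphenoxy]trimethylsilane F5, and retro-Brook rearrangement and triflation as in step 7 would give 2-(hex-1-en-2-yl)-4-methoxy-6-(trimethylsilyl)phenyl trifluoromethanesulfonate F6. Coupling of F6 with 6 and carbon dioxide as in step 8 would give 2-[2,4-bis(methoxymethoxy)-6-pentylphenoxy]-6-(hex-1-en-2-yl)-4-methoxybenzoic acid F7. Lemieux–Johnson cleavage of F7 (OsO4 cat., NaIO4, 2,6-lutidine, dioxane/H2O) would give 2-[2,4-bis(methoxymethoxy)-6-pentylphenoxy]-4-methoxy-6-pentanoylbenzoic acid F8, and the acid treatment of step 9 would turn F8 into 21.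

Step 7. Migration of silicon from oxygen to carbon may stay incomplete, or triflation of a phenolate flanked on both sides may be slow, with loss of the silyl group on work-up. The fallback runs from 10 to 16 and places the silyl group by directed ortho-metalation, not by halogen–metal exchange. Compound 10 would be silylated and ketalised as in step 6 to [2-(2-butyl-1,3-dioxolan-2-yl)-4-methoxyphenoxy]trimethylsilane F9, which would be desilylated (K2CO3 cat., MeOH, 0 °C) to 2-(2-butyl-1,3-dioxolan-2-yl)-4-methoxyphenol F10. Carbamoylation of F10 (i-PrNCO, Et3N, CH2Cl2) would give 2-(2-butyl-1,3-dioxolan-2-yl)-4-methoxyphenyl N-isopropylcarbamate F11. N-Silylation (Me3SiOTf, TMEDA, Et2O), ortho-lithiation next to the carbamate (n-BuLi, TMEDA, −78 °C) and quenching with Me3SiCl would give 2-(2-butyl-1,3-dioxolan-2-yl)-4-methoxy-6-(trimethylsilyl)phenyl N-isopropylcarbamate F12. Cleavage of the carbamate of F12 (DBU, Et2NH, MeCN, 40 °C) and triflation of the phenolate in the same flask (PhNTf2) would give 16.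

**Further compounds**

F1 | step 8 | 2-bromo-6-(2-butyl-1,3-dioxolan-2-yl)-4-methoxyphenol | CCCCC1(OCCO1)c1cc(OC)cc(Br)c1O
F2 | step 8 | 2-bromo-6-(2-butyl-1,3-dioxolan-2-yl)-4-methoxyphenyl trifluoromethanesulfonate | CCCCC1(OCCO1)c1cc(OC)cc(Br)c1OS(=O)(=O)C(F)(F)F
F3 | step 8 | 2-[2,4-bis(methoxymethoxy)-6-pentylphenoxy]-6-(2-butyl-1,3-dioxolan-2-yl)-4-methoxyphenyl trifluoromethanesulfonate | CCCCCc1cc(OCOC)cc(OCOC)c1Oc1cc(OC)cc(C2(CCCC)OCCO2)c1OS(=O)(=O)C(F)(F)F
F4 | step 6 | 2-bromo-6-(hex-1-en-2-yl)-4-methoxyphenol | C=C(CCCC)c1cc(OC)cc(Br)c1O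
F5 | step 6 | [2-bromo-6-(hex-1-en-2-yl)-4-methoxyphenoxy]trimethylsilane | C=C(CCCC)c1cc(OC)cc(Br)c1O[Si](C)(C)C
F6 | step 6 | 2-(hex-1-en-2-yl)-4-methoxy-6-(trimethylsilyl)phenyl trifluoromethanesulfonate | C=C(CCCC)c1cc(OC)cc([Si](C)(C)C)c1OS(=O)(=O)C(F)(F)F
F7 | step 6 | 2-[2,4-bis(methoxymethoxy)-6-pentylphenoxy]-6-(hex-1-en-2-yl)-4-methoxybenzoic acid | CCCCCc1cc(OCOC)cc(OCOC)c1Oc1cc(OC)cc(C(=C)CCCC)c1C(=O)O
F8 | step 6 | 2-[2,4-bis(methoxymethoxy)-6-pentylphenoxy]-4-methoxy-6-pentanoylbenzoic acid | CCCCCc1cc(OCOC)cc(OCOC)c1Oc1cc(OC)cc(C(=O)CCCC)c1C(=O)O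
F9 | step 7 | [2-(2-butyl-1,3-dioxolan-2-yl)-4-methoxyphenoxy]trimethylsilane | CCCCC1(OCCO1)c1cc(OC)ccc1O[Si](C)(C)C
F10 | step 7 | 2-(2-butyl-1,3-dioxolan-2-yl)-4-methoxyphenol | CCCCC1(OCCO1)c1cc(OC)ccc1O
F11 | step 7 | 2-(2-butyl-1,3-dioxolan-2-yl)-4-methoxyphenyl N-isopropylcarbamate | CCCCC1(OCCO1)c1cc(OC)ccc1OC(=O)NC(C)C
F12 | step 7 | 2-(2-butyl-1,3-dioxolan-2-yl)-4-methoxy-6-(trimethylsilyl)phenyl N-isopropylcarbamate | CCCCC1(OCCO1)c1cc(OC)cc([Si](C)(C)C)c1OC(=O)NC(C)C
A1 | direct plan | 5-(benzyloxy)-2-(ethynyloxy)-3-pentylphenol | CCCCCc1cc(OCc2ccccc2)cc(O)c1OC#C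
A2 | direct plan | 5-(benzyloxy)-2-(ethynyloxy)-3-pentylphenyl 3-(2-butyl-1,3-dioxolan-2-yl)prop-2-ynoate | CCCCCc1cc(OCc2ccccc2)cc(OC(=O)C#CC3(CCCC)OCCO3)c1OC#C
A3 | direct plan | methoxyethyne | COC#C
A4 | direct plan | 8-(benzyloxy)-1-(2-butyl-1,3-dioxolan-2-yl)-3-methoxy-6-pentyl-11H-dibenzo[b,e][1,4]dioxepin-11-one | CCCCCc1cc(OCc2ccccc2)cc3OC(=O)c4c(C5(CCCC)OCCO5)cc(OC)cc4Oc13
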